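**Retrosynthetic overview** (ring atoms numbered as in 1,2-dioxolane-3-acetic acid: C3 bears the acetic acid, C4 is the CH2, C5 bears the chain C1′–C10′)

1. Andavadoic acid 16 ⇐ methyl ester 15 ⇐ hydroxy ester 12, whose side chain carries a temporary hydroxyl at C2′ (erased by dehydration/diimide).
2. 12 ⇐ bicyclic peroxyketal 11 (a 2,6,7-trioxabicyclo[3.2.1]octane): Lewis-acid opening of the tether C–O bond by an acetate silyl ketene acetal sets C3 anti to the tether.
3. 11 ⇐ cyclopropanediol 8 + O2. Enabling feature: C3, C4 and C5 of the dioxolane are the three carbons of a 1,2-dimethylcyclopropan-1-ol (C3 = carbinol carbon, C5 = quaternary carbon). Homolysis of the C3–C5 bond and insertion of O2 expands the three-membered ring to the 1,2-dioxolane; the C2′ hydroxyl then bridges back to C3 as a six-membered ketal ring that sorts the C5 configuration.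
4. 8 ⇐ homoallylic acetate 7 (intramolecular Kulinkovich-type hydroxycyclopropanation) ⇐ alcohol 6 ⇐ (S)-epichlorohydrin 1 + (7-bromoheptyl)benzene 2 + isopropenyl Grignard; the C2′ stereocenter comes from 1.
5. Ring order: cyclopropane (step 4) → 1,2-dioxolane by two-atom ring expansion plus temporary tetrahydropyran ketal ring (step 5) → ketal ring opened again (step 6).

Key step: step 5

Assumption: (7-bromoheptyl)benzene is taken as a catalogue compound; if it is not, it is one step from 7-phenylheptan-1-ol with PBr3.

**Step 1**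
Reactants: 1 (S)-epichlorohydrin; 2 (7-bromoheptyl)benzene
Product: 5 (2S)-2-(8-phenyloctyl)oxirane, via 7-phenylheptylmagnesium bromide 3 (not isolated), via chlorohydrin 4 (not isolated)
Conditions: 2, Mg, THF, 40 °C; then CuI (10 mol %), 1, −40 → 0 °C; then 2 M NaOH, rt
Reagents that add atoms: none
Why: Cu-catalysed Grignard opening of the epoxide at its CH2 terminus and base-induced re-closure of the chlorohydrin (intramolecular Williamson reaction) shift the epoxide along the chain without touching the stereocenter of 1, which becomes C2 (S) of 5.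

**Step 2**
Reactants: 5 (2S)-2-(8-phenyloctyl)oxirane
Product: 6 (4S)-2-methyl-12-phenyldodec-1-en-4-ol
Conditions: isopropenylmagnesium bromide (1.5 equiv), CuI (10 mol %), THF, −30 → 0 °C; aq. NH4Cl
Reagents that add atoms: isopropenylmagnesium bromide, C=C(C)[Mg]Br
Why: Cu-catalysed SN2 opening of a terminal epoxide at the unsubstituted carbon installs the 1,1-disubstituted alkene (future C4, C5 and C5–CH3) and leaves the carbinol stereocenter (future C2′, S) untouched.

**Step 3**
Reactants: 6 (4S)-2-methyl-12-phenyldodec-1-en-4-ol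
Product: 7 (4S)-2-methyl-12-phenyldodec-1-en-4-yl acetate
Conditions: Ac2O, pyridine, DMAP (cat.), CH2Cl2, rt
Reagents that add atoms: acetic anhydride, CC(=O)OC(C)=O
Why: Standard DMAP-catalysed acylation; the acetyl group is the future C3 with its methyl group, and no stereocenter is formed or touched.

**Step 4**
Reactants: 7 (4S)-2-methyl-12-phenyldodec-1-en-4-yl acetate
Product: 8 2-[(2S)-2-hydroxy-10-phenyldecyl]-1,2-dimethylcyclopropan-1-ol (mixture of ring diastereomers)
Conditions: Ti(OiPr)4 (1.5 equiv), i-PrMgCl (3.5 equiv), Et2O, −50 → 0 °C; aq. NH4Cl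
Reagents that add atoms: none
Why: Intramolecular Kulinkovich-type hydroxycyclopropanation of a homoallylic ester: the titanacyclopropane formed by ligand exchange with the tethered alkene attacks the acetate carbonyl twice, the carbinol oxygen leaving as alkoxide, so the acetyl carbon becomes the cyclopropanol carbon; the two ring stereocenters form as a mixture, which is harmless because both are erased in step 5.

**Step 5**
Reactants: 8 2-[(2S)-2-hydroxy-10-phenyldecyl]-1,2-dimethylcyclopropan-1-ol
Product: 11 (1S,3S,5S)-1,5-dimethyl-3-(8-phenyloctyl)-2,6,7-trioxabicyclo[3.2.1]octane, via hydroperoxy ketone 9 (not isolated), via peroxy hemiketal 10 (not isolated)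
Conditions: Mn(acac)3 (5 mol %), O2 (1 atm), PhH, rt; then CSA (10 mol %), 4 Å MS, CH2Cl2, rt; chromatography
Reagents that add atoms: dioxygen, O=O
Why: The Mn(III) alkoxide of the tertiary cyclopropanol undergoes homolysis of its most substituted ring bond (C3–C5) to the tertiary β-keto radical, which captures O2 and is turned over to hydroperoxide 9; 9 adds to its own ketone to give the 1,2-dioxolan-3-ol 10, so the three-membered carbocycle has grown by both oxygen atoms into the five-membered peroxide ring, and acid then exchanges the hemiketal OH for the C2′ hydroxyl. The closest known reaction type is the manganese-catalysed aerobic oxidation of cyclopropanols to 1,2-dioxolan-3-ols, followed by the usual acid-catalysed alcohol exchange of peroxy hemiketals. The dioxolane closes 5-exo-trig (OOH onto C=O) and the temporary tetrahydropyran ring closes 6-exo-trig (C2′–OH onto the peroxycarbenium ion). Both ring stereocenters of 8 pass through a planar radical and a ketone, so all diastereomers of 8 converge; C3 is then fixed by the bridge, whereas C5 is formed without face selectivity and is sorted by the C2′ (S) stereocenter, because only the 5S epimer can carry the 8-phenyloctyl group exo (equatorial) on the chair of the bicycle, while the 5R epimer would have to hold it endo under the O–O bridge. The step needs regioselective ring cleavage, secured by the quaternary ring carbon (tertiary versus primary radical), and clean sorting of the C5 epimers, secured by the rigid [3.2.1] skeleton; since O2 capture is not expected to be face-selective, at most half of 8 can follow this path, and the 5R component of 10 should remain as a polar hemiketal (or a strained endo ketal) that is removed by chromatography.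

**Step 6**
Reactants: 11 (1S,3S,5S)-1,5-dimethyl-3-(8-phenyloctyl)-2,6,7-trioxabicyclo[3.2.1]octane
Product: 12 methyl 2-[(3R,5S)-5-[(2S)-2-hydroxy-10-phenyldecyl]-3,5-dimethyl-1,2-dioxolan-3-yl]acetate
Conditions: CH2=C(OMe)OTBS (3 equiv), TiCl4 (1.1 equiv), CH2Cl2, −78 °C; aq. NaHCO3
Reagents that add atoms: tert-butyl[(1-methoxyethenyl)oxy]dimethylsilane, C=C(OC)O[Si](C)(C)C(C)(C)C
Why: Lewis-acid-mediated substitution of an alkoxy-1,2-dioxolane by a silyl ketene acetal (Mukaiyama-type addition to a peroxycarbenium ion): TiCl4 binds the more basic tether oxygen, the C3–O(tether) bond ionises, and the nucleophile should enter on the face away from the departing titanium-bound side chain (inside attack on the envelope with C5–CH3 pseudo-axial), so that CH2CO2Me ends cis to the C5 methyl and C3 becomes R.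

**Step 7**
Reactants: 12 methyl 2-[(3R,5S)-5-[(2S)-2-hydroxy-10-phenyldecyl]-3,5-dimethyl-1,2-dioxolan-3-yl]acetate
Product: 15 methyl 2-[(3R,5S)-3,5-dimethyl-5-(10-phenyldecyl)-1,2-dioxolan-3-yl]acetate, via 2′-alkene 13 (not isolated), via 1′-alkene 14 (not isolated)
Conditions: Burgess reagent (3 equiv), PhH, 50 °C; then KO2CN=NCO2K (excess), AcOH, MeOH–CH2Cl2, rt
Reagents that add atoms: none
Why: Burgess dehydration (syn-elimination of the secondary sulfamate) removes the temporary C2′ stereocenter as a mixture of positional alkene isomers, and diimide reduction saturates both to the same chain without reducing the O–O bond; C3 and C5 are not touched.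

**Step 8**
Reactants: 15 methyl 2-[(3R,5S)-3,5-dimethyl-5-(10-phenyldecyl)-1,2-dioxolan-3-yl]acetate
Product: 16 andavadoic acid, 2-[(3R,5S)-3,5-dimethyl-5-(10-phenyldecyl)-1,2-dioxolan-3-yl]acetic acid
Conditions: LiOH (3 equiv), THF–H2O 3:1, 0 °C → rt; 1 M HCl to pH 3
Reagents that add atoms: lithium hydroxide, [Li+].[OH-]
Why: Saponification of the methyl ester under mild conditions; both ring stereocenters are quaternary and cannot epimerise by enolisation, and low temperature should suppress E1cB opening of the β-peroxy ester.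

**Compound list**

1 | (S)-epichlorohydrin, (2S)-2-(chloromethyl)oxirane | ClC[C@@H]1CO1 | starting material
2 | (7-bromoheptyl)benzene | BrCCCCCCCc1ccccc1 | starting material
3 | 7-phenylheptylmagnesium bromide | Br[Mg]CCCCCCCc1ccccc1 | intermediate
4 | (2S)-1-chloro-10-phenyldecan-2-ol (chlorohydrin, formed as its magnesium alkoxide) | ClC[C@@H](O)CCCCCCCCc1ccccc1 | intermediate
5 | (2S)-2-(8-phenyloctyl)oxirane | c1ccccc1CCCCCCCC[C@H]1CO1 | intermediate
6 | (4S)-2-methyl-12-phenyldodec-1-en-4-ol | C=C(C)C[C@@H](O)CCCCCCCCc1ccccc1 | intermediate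
7 | (4S)-2-methyl-12-phenyldodec-1-en-4-yl acetate | C=C(C)C[C@@H](OC(C)=O)CCCCCCCCc1ccccc1 | intermediate
8 | 2-[(2S)-2-hydroxy-10-phenyldecyl]-1,2-dimethylcyclopropan-1-ol (both ring carbons as mixtures) | CC1(O)CC1(C)C[C@@H](O)CCCCCCCCc1ccccc1 | intermediate
9 | (6S)-4-hydroperoxy-6-hydroxy-4-methyl-14-phenyltetradecan-2-one (both C4 epimers) | CC(=O)CC(C)(OO)C[C@@H](O)CCCCCCCCc1ccccc1 | intermediate
10 | 5-[(2S)-2-hydroxy-10-phenyldecyl]-3,5-dimethyl-1,2-dioxolan-3-ol (mixture at C3 and C5) | CC1(O)CC(C)(C[C@@H](O)CCCCCCCCc2ccccc2)OO1 | intermediate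
11 | (1S,3S,5S)-1,5-dimethyl-3-(8-phenyloctyl)-2,6,7-trioxabicyclo[3.2.1]octane | C[C@]12C[C@](C)(C[C@H](CCCCCCCCc3ccccc3)O1)OO2 | intermediate
12 | methyl 2-[(3R,5S)-5-[(2S)-2-hydroxy-10-phenyldecyl]-3,5-dimethyl-1,2-dioxolan-3-yl]acetate | COC(=O)C[C@@]1(C)C[C@](C)(C[C@@H](O)CCCCCCCCc2ccccc2)OO1 | intermediate
13 | methyl 2-[(3R,5S)-3,5-dimethyl-5-(10-phenyldec-2-en-1-yl)-1,2-dioxolan-3-yl]acetate (E/Z) | COC(=O)C[C@@]1(C)C[C@](C)(CC=CCCCCCCCc2ccccc2)OO1 | intermediate
14 | methyl 2-[(3R,5R)-3,5-dimethyl-5-(10-phenyldec-1-en-1-yl)-1,2-dioxolan-3-yl]acetate (E/Z; same ring geometry as 13, descriptor changed by priority only) | COC(=O)C[C@@]1(C)C[C@](C)(C=CCCCCCCCCc2ccccc2)OO1 | intermediate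
15 | methyl 2-[(3R,5S)-3,5-dimethyl-5-(10-phenyldecyl)-1,2-dioxolan-3-yl]acetate | COC(=O)C[C@@]1(C)C[C@](C)(CCCCCCCCCCc2ccccc2)OO1 | intermediate
16 | andavadoic acid, 2-[(3R,5S)-3,5-dimethyl-5-(10-phenyldecyl)-1,2-dioxolan-3-yl]acetic acid | C[C@]1(CCCCCCCCCCc2ccccc2)C[C@](C)(CC(=O)O)OO1 | target

**Step count and risks**

Total step count: 8. Longest linear sequence: 8 steps (from 1 or 2 to 16).

Steps most likely to fail:

1. Step 4 – the 1,1-disubstituted alkene may exchange onto titanium too slowly, so that the acetate is simply cleaved or reduced before the cyclopropane forms. The fallback sets out from 6 and returns at 8. Alcohol 6 is silylated (TBSCl, imidazole) to the silyl ether F1. Dibromocarbene addition (CHBr3, KOtBu, pentane) gives the gem-dibromocyclopropane F2. Bromine–lithium exchange and methylation (n-BuLi, −100 °C, then MeI) give the bromo(methyl)cyclopropane F3. A second exchange, borylation and oxidation with retention (t-BuLi, −78 °C; B(OMe)3; H2O2/NaOH) give the cyclopropanol silyl ether F4, and TBAF releases 8.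

2. Step 5 – the tertiary β-keto radical or its peroxyl successor may be lost to enone formation or alkoxyl-radical β-scission under Mn/O2, and the sorting of C5 epimers may be incomplete if the ketalisation is pushed too hard. The fallback sets out from 8 and returns at 9. FeCl3 in DMF at 0 °C opens the cyclopropanol through the same tertiary radical without oxygen and transfers chlorine, giving the β-chloro ketone F5. Silver-assisted perhydrolysis (AgOTf, anhydrous H2O2 in Et2O, 0 °C) then replaces the tertiary chloride by OOH to give 9, which is ketalised with CSA as in step 5 to 11.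

3. Step 6 – the ketal may ionise at the peroxide C–O bond instead of the tether C–O bond (loss of the O–O unit by fragmentation), or the small ketene acetal may add with poor facial selectivity. The fallback sets out from 11 and returns at 12. Allyltrimethylsilane with SnCl4 (CH2Cl2, −78 °C), a well-behaved nucleophile for peroxycarbenium ions, gives the allyl dioxolane F6 with the same stereochemical rationale. Ozonolysis with PPh3 work-up gives the aldehyde F7, Pinnick oxidation gives the acid F8, and TMSCHN2 gives 12.

**Further compounds**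

F1 | step 4 | tert-butyldimethyl{[(4S)-2-methyl-12-phenyldodec-1-en-4-yl]oxy}silane | C=C(C)C[C@@H](O[Si](C)(C)C(C)(C)C)CCCCCCCCc1ccccc1
F2 | step 4 | tert-butyl{[(2S)-1-(2,2-dibromo-1-methylcyclopropyl)-10-phenyldecan-2-yl]oxy}dimethylsilane (ring-carbon epimers) | BrC1(Br)CC1(C)C[C@@H](O[Si](C)(C)C(C)(C)C)CCCCCCCCc1ccccc1
F3 | step 4 | {[(2S)-1-(2-bromo-1,2-dimethylcyclopropyl)-10-phenyldecan-2-yl]oxy}(tert-butyl)dimethylsilane (ring diastereomers) | CC1(Br)CC1(C)C[C@@H](O[Si](C)(C)C(C)(C)C)CCCCCCCCc1ccccc1
F4 | step 4 | 2-[(2S)-2-{[tert-butyl(dimethyl)silyl]oxy}-10-phenyldecyl]-1,2-dimethylcyclopropan-1-ol (ring diastereomers) | CC1(O)CC1(C)C[C@@H](O[Si](C)(C)C(C)(C)C)CCCCCCCCc1ccccc1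
F5 | step 5 | (6S)-4-chloro-6-hydroxy-4-methyl-14-phenyltetradecan-2-one (both C4 epimers) | CC(=O)CC(C)(Cl)C[C@@H](O)CCCCCCCCc1ccccc1
F6 | step 6 | (2S)-1-[(3S,5S)-3,5-dimethyl-5-(prop-2-en-1-yl)-1,2-dioxolan-3-yl]-10-phenyldecan-2-ol | C=CC[C@@]1(C)C[C@](C)(C[C@@H](O)CCCCCCCCc2ccccc2)OO1
F7 | step 6 | 2-[(3R,5S)-5-[(2S)-2-hydroxy-10-phenyldecyl]-3,5-dimethyl-1,2-dioxolan-3-yl]acetaldehyde | O=CC[C@@]1(C)C[C@](C)(C[C@@H](O)CCCCCCCCc2ccccc2)OO1
F8 | step 6 | 2-[(3R,5S)-5-[(2S)-2-hydroxy-10-phenyldecyl]-3,5-dimethyl-1,2-dioxolan-3-yl]acetic acid | OC(=O)C[C@@]1(C)C[C@](C)(C[C@@H](O)CCCCCCCCc2ccccc2)OO1
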